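**Analysis of the target**

Target 16 is a mellein-type 3,4-dihydroisocoumarin. A benzene ring (ring A, C4a to C8a) is fused to a six-membered lactone (ring B: C1 carbonyl, O2, C3, C4), with a free hydroxyl at C8 and a (6Z)-pentadec-6-enyl chain at C3. C3 (R) is the only stereocentre, so its configuration cannot be relayed from anything else in the molecule and has to come from a chiral catalyst, reagent or building block. C3 sits between two methylene groups (C4 and the first chain carbon), so an open-chain carbonyl precursor offers almost no difference between its two faces; the difference is far larger once C3 is part of the flat bicyclic ring. The lactone is open to strong nucleophiles and bases, and the C8 hydroxyl, hydrogen-bonded to the lactone carbonyl, is acidic and consumes basic reagents. The C6'=C7' Z-alkene would be lost under hydrogenation and can isomerize under acid. The difficulties are therefore the contiguous 1,2,3-substitution of ring A, one isolated stereocentre, and a Z-alkene that must be kept away from every reductive step. The plan rests on one feature: C8 (oxygen), C8a (bearing the carboxyl carbon C1) and C4a (bearing C4) are neighbours on ring A. That is the pattern left when a 3-alkoxybenzyne takes up a carbon nucleophile at the aryne carbon remote from oxygen and carbon dioxide at the carbon next to it. With an acetylide as the nucleophile, the carboxylate can close ring B onto the alkyne, and C3 appears as an sp2 carbon of an isocoumarin, ready for enantioselective hydrogenation.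

**Retrosynthetic reasoning**

The O–CH3 bond at C8 is cut last, so 16 comes from methyl ether 14 through the boron ester 15. The methyl group is already present in the aryne precursor 4, where it directs the regiochemistry of ring-A substitution. It also keeps the phenol silent through the basic and oxidative steps. Its position peri to the lactone carbonyl makes a chelation-assisted cleavage selective, so the forward step only has to remove it without touching the alkene or the lactone.

The C6'=C7' double bond of 14 is cut next, giving aldehyde 11 and ylide 13, which is made from phosphonium salt 12. Cutting here divides the lipophilic chain into a purchasable nine-carbon piece and a six-carbon tether. It also places the Z-alkene after all hydrogenation steps. The forward Wittig reaction has to give the Z isomer and leave the lactone alone.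

Aldehyde 11 is traced back through alcohol 10 to benzyl ether 9. These are two changes of functional group with no change of skeleton: oxidation of a primary alcohol, and hydrogenolytic release of that alcohol. The debenzylation is the last reduction of the route and is placed before the alkene exists.

In 9 the two C–H bonds at C3 and C4 are removed, which leads to isocoumarin 8. This turns the stereochemical problem into face selection on a planar enol lactone, where the ring itself lets a chiral hydrogenation catalyst tell the faces apart. The forward step must add hydrogen to one face only and leave the benzyl ether and both arenes intact.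

Isocoumarin 8 is cut at three bonds at once: C4a–C4, C8a–C1 and O2–C3. This gives alkyne 3, aryne precursor 4 and carbon dioxide 5. In the forward sense they pass through aryne 6 and carboxylate 7. The three bonds are cut together because they are the bonds around the contiguous C8/C8a/C4a triad. The methoxy group of 6 decides which aryne carbon receives carbon and which receives the carboxyl group, so ring A needs no stepwise functionalization. The forward reaction must capture 6 regioselectively, insert 5, and close ring B in the 6-endo mode.

Alkyne 3 is cut at its benzyl–oxygen bond to give oct-7-yn-1-ol 1, by way of alkoxide 2. The benzyl ether is chosen for the side-chain oxygen because it is inert to the fluoride and carbonate used to release 6. A silyl ether would be at risk there.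

**Alternatives that were turned down**

Alternative 1: Ring A is cut at C6–C7 and C4a–C8a, leading back to the (R)-dihydropyranone A2 and 1-methoxy-1,3-bis(trimethylsilyloxy)buta-1,3-diene A3.
- Forward key step: the terminal carbon of A3 adds to the enol-ether carbon of A2, its central carbon condenses with the ketone, and the ring oxygen is expelled. Salicylate A1 results, with the C3 oxygen present as a free secondary alcohol, and lactonization would give 16.
- For it: the stereocentre is fixed early, for example by a catalytic enantioselective hetero-Diels–Alder reaction. The phenol arrives unprotected, so no ether cleavage is needed at the end. The [3+3] benzannulation of bis(silyloxy)dienes with open-chain alkoxy enones is a known reaction type.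
- Against it: in A2 the ring oxygen is beta to the ketone on both sides. Under the Lewis acid the C2–O bond can be lost by elimination as readily as the C6–O bond, and that would destroy the stereocentre. The order of the two C–C bond formations is not enforced. The Z-alkenyl chain must be built into A2 beforehand, which costs several steps and then exposes the alkene to a strong Lewis acid.
- Comparison: on the end game this alternative is stronger, since the chosen plan has to carry and remove a methyl ether. The chosen plan offers a ring-A pattern fixed by aryne polarization instead of by competing addition modes, all core bonds made from purchasable components in one catalytic operation, and a stereocentre set on a rigid ring where no elimination can reach it.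

Alternative 2: The C1–O2 and O2–C3 bonds are traced back to oxygen insertion into the C1–C2 bond of racemic indanone A4.
- Forward key step: a Baeyer–Villiger monooxygenase oxidizes A4 with migration of the secondary alkyl carbon while the slow-reacting enantiomer racemizes through its enol. The product is methyl ether A5, which is identical with 14.
- For it: ring expansion and stereocentre come in one step. No metal or pressure equipment is needed. The Z-alkene can be present from the start, since no hydrogenation follows. A4 is available by a simple alpha-alkylation. In step count it equals or beats the chosen plan.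
- Against it: migration of the alkyl carbon in preference to an electron-rich aryl carbon runs against the innate migratory preference and depends entirely on the enzyme pocket. That pocket must accept a fifteen-carbon lipophilic chain and a methoxy group next to the ketone. The substrate is barely soluble in the aqueous medium. The configuration delivered is fixed by the protein and cannot simply be inverted.
- Comparison: the chosen plan answers the same questions with small-molecule catalysts. Regiochemistry follows from the polarization of aryne 6, and both antipodes of the hydrogenation ligands can be had, so the R series is reachable whatever the intrinsic sense of induction.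

Alternative 3: Ring A is cut at C8–C8a and C4a–C5 into 1-methoxycyclohexa-1,3-diene A6 and the (R)-silyloxy ynoate A7.
- Forward key step: a Diels–Alder reaction, oriented so that the oxygen-bearing diene terminus bonds to the ester-bearing alkyne carbon, gives a bicyclo[2.2.2]octadiene. This expels its two-carbon bridge in a retro-Diels–Alder step and leaves benzoate A8. Desilylation, lactonization and demethylation would follow.
- For it: it is metal-free and the orientation follows the usual ortho rule. The stereocentre comes from an acyclic precursor of secure configuration, so no asymmetric catalysis on the ring system is needed. On reliability of the stereocentre it is at least as strong as the chosen plan.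
- Against it: an ynoate with an alkyl group on its beta carbon is a sluggish dienophile, and the extrusion needs prolonged heating at high temperature. Under such conditions A6 can isomerize out of conjugation or aromatize by loss of its methoxy group, and a long Z-alkenyl chain is open to ene and isomerization processes. A7 itself takes several steps, and three steps still follow the key step.
- Comparison: the chosen plan reaches the same 1,2,3-pattern at moderate temperature from two simple partners and carbon dioxide, closes the lactone in the same operation, and keeps the alkene out of every harsh step.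

Key step: step 2

Assumption: the ligand antipodes that give 3R in step 3 are to be fixed in a first run, both series being available.

**Route**

Step 1
Reactants: 1 oct-7-yn-1-ol
Product: 3 8-(benzyloxy)oct-1-yne, via sodium oct-7-yn-1-olate 2 (not isolated)
Conditions: NaH (1.2 equiv), BnBr (1.1 equiv), Bu4NI (cat.), THF, 0 °C to rt
Reagents that add atoms: benzyl bromide, BrCc1ccccc1
Why: Williamson ether synthesis; NaH removes only the hydroxyl proton (the alkyne C–H is much less acidic under these conditions) and alkoxide 2 displaces bromide from the benzylic halide. The benzyl ether is inert to the hot fluoride and carbonate of step 2 and can be removed by hydrogenolysis before the alkene exists.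

Step 2
Reactants: 3 8-(benzyloxy)oct-1-yne; 4 3-methoxy-2-(trimethylsilyl)phenyl trifluoromethanesulfonate; 5 carbon dioxide
Product: 8 3-[6-(benzyloxy)hexyl]-8-methoxy-1H-isochromen-1-one, via 3-methoxybenzyne 6 (not isolated), via cesium 2-alkynyl-6-methoxybenzoate 7 (not isolated)
Conditions: CuCl(IPr) (10 mol %; IPr = 1,3-bis(2,6-diisopropylphenyl)imidazol-2-ylidene), CsF (3 equiv), Cs2CO3 (20 mol %), CO2 (1 atm), MeCN, 80 °C, 4 (1.5 equiv) added slowly
Reagents that add atoms: none
Why: This is the known three-component coupling of an aryne, a terminal alkyne and CO2 to a 3-substituted isocoumarin under an N-heterocyclic-carbene complex of monovalent copper. CsF removes the trimethylsilyl group of 4 and triflate departs, so aryne 6 is released slowly into a solution in which 3 is held as its copper acetylide. The acetylide adds across the strained triple bond with its carbon on the aryne carbon remote from the methoxy group (bond C4a–C4) and copper on the carbon next to it (future C8a), because the inductively withdrawing oxygen distorts the aryne toward attack at the remote carbon and stabilizes the carbon–metal bond beside it. CO2 then inserts into this aryl–copper bond (bond C8a–C1) to give the copper-bound carboxylate, drawn as cesium salt 7. Ring B is closed by 6-endo-dig anti addition of the carboxylate oxygen to the copper-activated alkyne (bond O2–C3), and the 4-cuprated isocoumarin is protonated by a further molecule of 3, which returns the acetylide. No stereocentre is formed. The step needs regioselective aryne capture, carboxylation of the arylcopper before it is protonated, and 6-endo in preference to 5-exo closure: the methoxy group secures the first, the CO2 atmosphere with slow aryne release the second, and the alkyl-substituted distal alkyne carbon, which bears the positive character under copper activation and leads to an unstrained six-membered enol lactone, the third. The benzyl ether and the aryl methyl ether are inert to fluoride, carbonate and copper.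

Step 3
Reactants: 8 3-[6-(benzyloxy)hexyl]-8-methoxy-1H-isochromen-1-one
Product: 9 (3R)-3-[6-(benzyloxy)hexyl]-8-methoxy-3,4-dihydro-1H-isochromen-1-one
Conditions: catalyst from Ru(2-methylallyl)2(cod) (5 mol %), SINpEt·HBF4 (1,3-bis[1-(naphthalen-1-yl)ethyl]-4,5-dihydroimidazolium tetrafluoroborate), KOt-Bu and 1,2-diphenylethylenediamine (ligand antipodes chosen for 3R); NaOt-Bu (cat.), H2 (50 bar), n-hexane/toluene, 25 °C
Reagents that add atoms: none
Why: Enantioselective hydrogenation of the C3=C4 enol lactone of an isocoumarin with a chiral carbene–diamine complex of divalent ruthenium is a known reaction for 3-alkyl and 8-alkoxy members of this class. Hydrogen is delivered to one face of the planar ring B, selected by the chiral pocket of the naphthylethyl-substituted carbene and the diamine, which sets C3 as R. The benzyl ether, both benzene rings and the lactone are not reduced, and no other alkene is present yet.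

Step 4
Reactants: 9 (3R)-3-[6-(benzyloxy)hexyl]-8-methoxy-3,4-dihydro-1H-isochromen-1-one
Product: 10 (3R)-3-(6-hydroxyhexyl)-8-methoxy-3,4-dihydro-1H-isochromen-1-one
Conditions: H2 (1 atm), Pd/C (10 wt %), EtOAc, rt
Reagents that add atoms: none
Why: Hydrogenolysis of a benzyl ether over Pd/C; the lactone C3–O bond is homobenzylic and is not cleaved, and the aryl methyl ether and C3 are unaffected. This is the last reductive step and precedes the introduction of the Z-alkene.

Step 5
Reactants: 10 (3R)-3-(6-hydroxyhexyl)-8-methoxy-3,4-dihydro-1H-isochromen-1-one
Product: 11 6-[(3R)-8-methoxy-1-oxo-3,4-dihydro-1H-isochromen-3-yl]hexanal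
Conditions: Dess–Martin periodinane (1.2 equiv), CH2Cl2, 0 °C to rt
Reagents that add atoms: none
Why: Dess–Martin oxidation takes the primary alcohol to the aldehyde under near-neutral conditions without over-oxidation. C3 is remote from the new carbonyl and cannot epimerize.

Step 6
Reactants: 11 6-[(3R)-8-methoxy-1-oxo-3,4-dihydro-1H-isochromen-3-yl]hexanal; 12 nonyltriphenylphosphonium bromide
Product: 14 (3R)-8-methoxy-3-[(6Z)-pentadec-6-en-1-yl]-3,4-dihydro-1H-isochromen-1-one, via nonylidenetriphenylphosphorane 13 (not isolated)
Conditions: 12 (1.5 equiv), NaN(SiMe3)2 (1.4 equiv), THF, 0 °C; then 11, −78 °C to rt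
Reagents that add atoms: none
Why: Wittig reaction of a non-stabilized ylide under lithium-free conditions; ylide 13 adds to the aldehyde at low temperature through a kinetically formed cis-oxaphosphetane that collapses to the Z-alkene. The aldehyde reacts much faster than the lactone carbonyl, which is flanked by the methoxy group and the ring, so ring B should stay intact.

Step 7
Reactants: 14 (3R)-8-methoxy-3-[(6Z)-pentadec-6-en-1-yl]-3,4-dihydro-1H-isochromen-1-one
Product: 16 (3R)-8-hydroxy-3-[(6Z)-pentadec-6-en-1-yl]-3,4-dihydro-1H-isochromen-1-one, via aryloxydichloroborane 15 (not isolated)
Conditions: BCl3 (1 M in CH2Cl2, 2.5 equiv), CH2Cl2, −78 to 0 °C; aq. NaHCO3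
Reagents that add atoms: none
Why: Chelation-assisted ether cleavage; BCl3 binds the lactone carbonyl and the neighbouring methoxy oxygen, chloride removes the methyl group, and aqueous work-up hydrolyses boron ester 15 to the hydrogen-bonded phenol. At low temperature BCl3 should not add to an isolated dialkyl alkene, and the lactone and C3 are untouched.

**Compound list**

1 | oct-7-yn-1-ol | C#CCCCCCCO | starting material
2 | sodium oct-7-yn-1-olate | [Na+].[O-]CCCCCCC#C | intermediate (not isolated)
3 | 8-(benzyloxy)oct-1-yne | C#CCCCCCCOCc1ccccc1 | intermediate
4 | 3-methoxy-2-(trimethylsilyl)phenyl trifluoromethanesulfonate | COc1cccc(OS(=O)(=O)C(F)(F)F)c1[Si](C)(C)C | starting material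
5 | carbon dioxide | O=C=O | starting material
6 | 3-methoxy-1,2-didehydrobenzene (3-methoxybenzyne) | COC1=CC=CC#C1 | intermediate (not isolated)
7 | cesium 2-[8-(benzyloxy)oct-1-yn-1-yl]-6-methoxybenzoate (copper-bound in the cycle) | COc1cccc(C#CCCCCCCOCc2ccccc2)c1C(=O)[O-].[Cs+] | intermediate (not isolated)
8 | 3-[6-(benzyloxy)hexyl]-8-methoxy-1H-isochromen-1-one | COc1cccc2C=C(CCCCCCOCc3ccccc3)OC(=O)c12 | intermediate
9 | (3R)-3-[6-(benzyloxy)hexyl]-8-methoxy-3,4-dihydro-1H-isochromen-1-one | c1ccccc1COCCCCCC[C@@H]1Cc2cccc(OC)c2C(=O)O1 | intermediate
10 | (3R)-3-(6-hydroxyhexyl)-8-methoxy-3,4-dihydro-1H-isochromen-1-one | OCCCCCC[C@@H]1Cc2cccc(OC)c2C(=O)O1 | intermediate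
11 | 6-[(3R)-8-methoxy-1-oxo-3,4-dihydro-1H-isochromen-3-yl]hexanal | O=CCCCCC[C@@H]1Cc2cccc(OC)c2C(=O)O1 | intermediate
12 | nonyltriphenylphosphonium bromide | CCCCCCCCC[P+](c1ccccc1)(c1ccccc1)c1ccccc1.[Br-] | starting material
13 | nonylidenetriphenylphosphorane | CCCCCCCCC=P(c1ccccc1)(c1ccccc1)c1ccccc1 | intermediate (not isolated)
14 | (3R)-8-methoxy-3-[(6Z)-pentadec-6-en-1-yl]-3,4-dihydro-1H-isochromen-1-one | CCCCCCCC/C=C\CCCCC[C@@H]1Cc2cccc(OC)c2C(=O)O1 | intermediate
15 | (3R)-8-(dichloroboranyloxy)-3-[(6Z)-pentadec-6-en-1-yl]-3,4-dihydro-1H-isochromen-1-one | CCCCCCCC/C=C\CCCCC[C@@H]1Cc2cccc(OB(Cl)Cl)c2C(=O)O1 | intermediate (not isolated)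
16 | (3R)-8-hydroxy-3-[(6Z)-pentadec-6-en-1-yl]-3,4-dihydro-1H-isochromen-1-one | CCCCCCCC/C=C\CCCCC[C@@H]1Cc2cccc(O)c2C(=O)O1 | target

Total step count: 7. Longest linear sequence: 7 steps (1 to 16).

**Steps least certain to work**

Step 2 (key step).
- What may go wrong: the three bimolecular events may not mesh. The copper acetylide can be carboxylated directly. The arylcopper can be protonated before CO2 inserts, which amounts to simple hydroalkynylation of the aryne. The aryne can oligomerize. Ring closure can leak into the 5-exo mode.
- Why: an alkyl acetylide is a weaker aryne trap than an aryl acetylide, and the arylcopper carbon carries two ortho substituents.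
- Fallback: a stepwise construction that sets out from 3 and comes back at 8. Sonogashira coupling of 3 with purchased methyl 2-bromo-6-methoxybenzoate F1 (PdCl2(PPh3)2, CuI, Et3N, 70 °C) would give methyl 2-[8-(benzyloxy)oct-1-yn-1-yl]-6-methoxybenzoate F2. Saponification (LiOH, aqueous THF/MeOH, heat) would give 2-[8-(benzyloxy)oct-1-yn-1-yl]-6-methoxybenzoic acid F3. Cycloisomerization with a catalytic amount of TfOH in CH2Cl2 should then close ring B in the 6-endo-dig mode and give 8, because protonation places the positive charge on the alkyl-bearing alkyne carbon.

Step 3.
- What may go wrong: face discrimination may be insufficient, or turnover slow. The opposite sense of induction is not a failure, since the ligand antipodes can be exchanged.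
- Why: the C3 substituent is a long, flexible, unbranched chain, and the methoxy group sits next to the lactone carbonyl.
- Fallback: take the stereocentre from a resolved epoxide, setting out from 3 and coming back at 9.
  - Semihydrogenation of 3 (H2, Pd/CaCO3 poisoned with Pb(OAc)2, quinoline) would give 8-(benzyloxy)oct-1-ene F4.
  - Epoxidation with m-chloroperbenzoic acid would give racemic 2-[6-(benzyloxy)hexyl]oxirane F5.
  - Hydrolytic kinetic resolution with a chiral (salen)Co(OAc) catalyst of trivalent cobalt and 0.55 equiv of water would leave (2R)-2-[6-(benzyloxy)hexyl]oxirane F6. The catalyst enantiomer is chosen so that the S epoxide is removed as (2S)-8-(benzyloxy)octane-1,2-diol F7.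
  - Purchased N,N-diethyl-2-methoxy-6-methylbenzamide F8 would be lithiated at its benzylic methyl group (s-BuLi, THF, −78 °C). The anion would open F6 at the terminal carbon to give N,N-diethyl-2-[(2R)-8-(benzyloxy)-2-hydroxyoctyl]-6-methoxybenzamide F9.
  - Acid-promoted lactonization (p-TsOH, toluene, reflux) would give 9. No bond to the stereocentre is broken on the way.

Step 6.
- What may go wrong: Z selectivity may erode through stereochemical drift of the oxaphosphetane, and the basic ylide may enolize the aldehyde.
- Why: the ylide is a strong base and the selectivity is purely kinetic. An E isomer would be hard to remove from a fifteen-carbon chain.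
- Fallback: sets out from 11 and comes back at 14. Methylenation of 11 with Ph3P=CH2 (from Ph3PCH3Br and KOt-Bu) would give (3R)-3-(hept-6-en-1-yl)-8-methoxy-3,4-dihydro-1H-isochromen-1-one F10. Z-selective cross-metathesis of F10 with an excess of purchased dec-1-ene F11 would give 14. The catalyst would be a cyclometalated ruthenium alkylidene of the type Ru(NO3)(=CH-C6H4-2-Oi-Pr)(NHC), in which the N-adamantyl group of the carbene is bound to the metal through carbon. Here the alkene geometry is set by the catalyst and not by the ylide.

Step 7.
- What may go wrong: the ether cleavage may be incomplete. If it has to be forced, the alkene may isomerize or take up HCl.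
- Why: the Lewis acid and the HCl it releases share the flask with the Z-alkene.
- Fallback: change the order so that the alkene never meets the Lewis acid, setting out from 9 and coming back at 16. BCl3 in CH2Cl2 would cleave the benzyl ether and the methyl ether of 9 in one operation and give (3R)-8-hydroxy-3-(6-hydroxyhexyl)-3,4-dihydro-1H-isochromen-1-one F12. Parikh–Doering oxidation (SO3·pyridine, DMSO, i-Pr2NEt), which leaves the electron-poor, hydrogen-bonded phenol alone, would give 6-[(3R)-8-hydroxy-1-oxo-3,4-dihydro-1H-isochromen-3-yl]hexanal F13. A Wittig reaction with at least two equivalents of ylide 13, the first serving to deprotonate the phenol, would give 16 directly.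

**Further compounds**

F1 | step 2 | methyl 2-bromo-6-methoxybenzoate | COC(=O)c1c(Br)cccc1OC
F2 | step 2 | methyl 2-[8-(benzyloxy)oct-1-yn-1-yl]-6-methoxybenzoate | COC(=O)c1c(OC)cccc1C#CCCCCCCOCc1ccccc1
F3 | step 2 | 2-[8-(benzyloxy)oct-1-yn-1-yl]-6-methoxybenzoic acid | OC(=O)c1c(OC)cccc1C#CCCCCCCOCc1ccccc1
F4 | step 3 | 8-(benzyloxy)oct-1-ene | C=CCCCCCCOCc1ccccc1
F5 | step 3 | racemic 2-[6-(benzyloxy)hexyl]oxirane | C1OC1CCCCCCOCc1ccccc1
F6 | step 3 | (2R)-2-[6-(benzyloxy)hexyl]oxirane | C(c1ccccc1)OCCCCCC[C@@H]1CO1
F7 | step 3 | (2S)-8-(benzyloxy)octane-1,2-diol | OC[C@@H](O)CCCCCCOCc1ccccc1
F8 | step 3 | N,N-diethyl-2-methoxy-6-methylbenzamide | CCN(CC)C(=O)c1c(C)cccc1OC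
F9 | step 3 | N,N-diethyl-2-[(2R)-8-(benzyloxy)-2-hydroxyoctyl]-6-methoxybenzamide | CCN(CC)C(=O)c1c(OC)cccc1C[C@H](O)CCCCCCOCc1ccccc1
F10 | step 6 | (3R)-3-(hept-6-en-1-yl)-8-methoxy-3,4-dihydro-1H-isochromen-1-one | C=CCCCCC[C@@H]1Cc2cccc(OC)c2C(=O)O1
F11 | step 6 | dec-1-ene | C=CCCCCCCCC
F12 | step 7 | (3R)-8-hydroxy-3-(6-hydroxyhexyl)-3,4-dihydro-1H-isochromen-1-one | OCCCCCC[C@@H]1Cc2cccc(O)c2C(=O)O1
F13 | step 7 | 6-[(3R)-8-hydroxy-1-oxo-3,4-dihydro-1H-isochromen-3-yl]hexanal | O=CCCCCC[C@@H]1Cc2cccc(O)c2C(=O)O1
A1 | alternative 1 | methyl 2-hydroxy-6-[(2R,8Z)-2-hydroxyheptadec-8-en-1-yl]benzoate | CCCCCCCC/C=C\CCCCC[C@@H](O)Cc1cccc(O)c1C(=O)OC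
A2 | alternative 1 | (2R)-2-[(6Z)-pentadec-6-en-1-yl]-2,3-dihydro-4H-pyran-4-one | CCCCCCCC/C=C\CCCCC[C@@H]1CC(=O)C=CO1
A3 | alternative 1 | 1-methoxy-1,3-bis(trimethylsilyloxy)buta-1,3-diene | COC(O[Si](C)(C)C)=CC(=C)O[Si](C)(C)C
A4 | alternative 2 | racemic 7-methoxy-2-[(6Z)-pentadec-6-en-1-yl]-2,3-dihydro-1H-inden-1-one | CCCCCCCC/C=C\CCCCCC1Cc2cccc(OC)c2C1=O
A5 | alternative 2 | (3R)-8-methoxy-3-[(6Z)-pentadec-6-en-1-yl]-3,4-dihydro-1H-isochromen-1-one | CCCCCCCC/C=C\CCCCC[C@@H]1Cc2cccc(OC)c2C(=O)O1
A6 | alternative 3 | 1-methoxycyclohexa-1,3-diene | COC1=CC=CCC1
A7 | alternative 3 | methyl (5R,11Z)-5-[(tert-butyldimethylsilyl)oxy]icos-11-en-2-ynoate | CCCCCCCC/C=C\CCCCC[C@@H](O[Si](C)(C)C(C)(C)C)CC#CC(=O)OC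
A8 | alternative 3 | methyl 2-[(2R,8Z)-2-[(tert-butyldimethylsilyl)oxy]heptadec-8-en-1-yl]-6-methoxybenzoate | CCCCCCCC/C=C\CCCCC[C@@H](O[Si](C)(C)C(C)(C)C)Cc1cccc(OC)c1C(=O)OC
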